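All constants stand for no real mixture; the flask was simulated.

In a one-step world, starting material meets partner and becomes target; this flask has rivals.

| flask | starting material | partner | protic impurity | time | remark | temperature |
|---|---|---|---|---|---|---|
| south | 0.10 M | 0.0950 M (fed, over 30 h) | 0.0500 M | 40 h | the addition at 40 °C, then warmed to 60 °C; the feed brings no volume worth counting |  |
| north-west | 0.10 M | 0.0950 M | 0.0500 M | 40 h | everything together at the start | 60 °C |
| west | 0.10 M (fed, over 30 h) | 0.0950 M | 0.0500 M | 40 h | all else is in the flask from the start; the feed brings no volume worth counting | 60 °C |
| south-west | 0.10 M | 0.0950 M (fed, over 30 h) | 0.0500 M | 40 h | all else is in the flask from the start; the feed brings no volume worth counting | 60 °C |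

    starting material + partner → target (k1 = 7.83 /M/h, Ea1 = 84.0 kJ/mol)
    starting material → side product A (k2 = 1.31 /h, Ea2 = 114 kJ/mol)
    2 starting material → side product B (k3 = 0.686 /M/h, Ea3 = 78.0 kJ/mol)
    starting material + protic impurity → quenched substrate (k4 = 0.237 /M/h, Ea4 = 86.0 kJ/mol)
    starting material + target → side product C (k5 = 0.849 /M/h, Ea5 = 78.0 kJ/mol)
    2 partner → self-condensation product (k6 = 0.469 /M/h, Ea6 = 94.0 kJ/mol)
    (constants at 60 °C)

- a species is counted by the starting material in it: one side product B or side product C counts as two
- two of one species on the left: rate k times its square, two consumed each time
- at 60 °C the constants are as listed, elsewhere as the activation energies make them

- which flask leads in amount of target, in percent of the starting material charged ("all alike" within 1.5 percentage points) (south / north-west / west / south-west / all alike)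
- how much target is there at the end, in percent of the starting material charged: south
- how much target is there at the end, in percent of the starting material charged: north-west
- how much target is there at the end, in percent of the starting material charged: west
- how much target is there at the end, in percent of the starting material charged: south-west

This is my note for the bench. At 60 °C, starting material lasts about 0.763 h by the route to side product A alone, so partner has to be on hand during that short life. I count turns: the constant of the target step times the partner on hand, over the constant of the step to side product A. This turn count, the selectivity factor, says how many turns go to target for each turn lost to side product A. At the full charge of partner it is 0.568, which gives target a share of 36.2% when reckoned against side product A.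

In north-west the count starts there and falls as partner is used, so I expect target under that share. In west, partner at full charge has a first half-life of 11.2 h by self-condensation, shorter than the feed of 30 h, so the count sinks during the feed. In south-west, the count grows from nothing with the feed, and summed over the life of starting material it gives target near 1.44% of the charge, so I expect little target there. I don't reckon south, so I name no leader.

When you come, I expect products and leftover partner in the flasks. Don't warm south before its feed ends. The route to side product A has the steeper activation energy, 114 kJ/mol against 84.0 kJ/mol, so at equal partner warmth lowers the count.

The forecast gives south 15.2%, north-west 29.2%, west 18.5% and south-west 1.3%, with north-west leading. Its ground is this: “the partner must be present while starting material survives”. My south-west figure stands a little above its figure.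

The flasks end at south 15.0%, north-west 29.1%, west 17.7% and south-west 1.10%, so north-west leads. In north-west at 0.358 h, starting material goes to side product A 2.2 times as fast as to target, a count of 0.454, lower than the 0.568 at the start. North-west ends with 65.6% side product A. The neighbour of north-west charged with 0.24 M of partner starts at a count of 1.43, a share of 58.8%, and ends with 51.6% target.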